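Charge the flask with c(substrate) 0.10 M and c(coupling partner) 0.0950 M, less than the substrate, so coupling partner is the limiting reagent. Expect product to level off near 0.950 of the substrate charged: the north-east run reads 94.6 % at 5.00 min and 94.6 % at 8.00 min.

| flask | substrate | coupling partner | free catalyst | added ligand | remark |
|---|---|---|---|---|---|
| south-west | 0.14 M | 0.95 equiv | 1.3 mol% | 0.88 mM | run made earlier |
| north-east | 0.22 M | 0.95 equiv | 1.3 mol% | 0.88 mM | run made earlier |
| south | 0.10 M | 0.95 equiv | 0.65 mol% | 0.88 mM | run made earlier |
| flask | 0.10 M | 0.950 equiv | 1.3 mol% | 0.88 mM |  |

- south-west (time / min: product / %, substrate / %): 0.667: 23.5, 75.8; 1.33: 44.6, 55.4; 3.00: 77.2, 22.2; 8.00: 94.5, 3.5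
- north-east (time / min: product / %, substrate / %): 1.00: 43.6, 54.5; 3.00: 88.5, 8.9; 5.00: 94.6, 3.2; 8.00: 94.6, 3.5
- south (time / min: product / %, substrate / %): 2.00: 25.8, 74.2; 4.00: 44.1, 55.3; 6.00: 60.0, 39.6; 8.00: 73.3, 28.4

(scatter of a reading: 1 percentage point)

- apparent order in coupling partner when 20 % of the substrate are converted (percent change of the rate of making product for one percent more coupling partner charged)

At 20 % conversion, c(coupling partner) is 0.0750 M, and the same amount has been consumed whatever the excess. Use the gear, c(coupling partner charged) over c(coupling partner left) at fixed conversion, 1.27: one percent more charged means that many percent more left. Multiply the local order in coupling partner by the gear to get the apparent order. The gear is arithmetic on the charge, so the uncertain factor is the local order.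

The forecast says 0.55, from a local order near 0.4. On the split between the reagents it says: “Substrate and partner fall almost together in these runs, so the split between them is poorly determined.”

The flask gives 0.52.

    free catalyst + added ligand ⇌ idle complex, settled at all times (K = 28000 M⁻¹)
    coupling partner + catalyst intermediate A → catalyst intermediate B (k = 13.0 M⁻¹ s⁻¹)
    substrate + free catalyst → catalyst intermediate A (k = 150 M⁻¹ s⁻¹)
    catalyst intermediate B → by-product + catalyst intermediate C (k = 160 s⁻¹)
    catalyst intermediate C → free catalyst + product (k = 1.20 s⁻¹)

Divide out the gear: 0.52 over 1.27 leaves a local order of 0.413. In the north-east run, charged at 0.95 equiv as well, the gear at 20 % conversion is 1.27. In the flask at 1.91 min, free catalyst has a half-life of 0.089 s towards catalyst intermediate A, far shorter than the 1.7 min of coupling partner by its step. At 1.00 min, free catalyst stands at 2.91 % of the catalyst charged and catalyst intermediate A at 35.8 %.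

The readings were computed with constants of no real substance; scatter was added.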